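**Plan**

1. Retrosynthesis: cut C12–C13 (sp3–sp2 coupling of the side arm), put two helpers back on ring A (an OH at C2, a C4=CH2 in place of one methyl), then cut C2–C3 and C5–C10 together, then C8–C9 (Ireland–Claisen) and the ester C–O bond.
2. Feature used: in ring A, C10(Me)–C1–C2 is the chain of a β-methyl enal (electrophilic at C10 and at C2), and C5–C4–C3 is a Me2C=CH (prenyl) end whose alkene carbon C5 and methyl carbon C3 can each act once as an ene donor. The C6=C7 alkene of ring B is carried in the chain as a Z-alkene.
3. Forward: acyclic enal 18 (stereocenters only at C8 and C9) is folded by Me2AlCl through two consecutive ene reactions, ring B first (C5–C10), then ring A (C2–C3).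
4. Stereochemistry: one carbinol from a Corey–Bakshi–Shibata reduction is relayed by the chair Ireland–Claisen shift to C8 and C9; these direct C5 and C10 in the cascade (trans ring fusion).
5. After the cascade: C4=CH2 becomes CMe2 (HAT hydromethylation), the C2–OH is removed (Barton–McCombie), and chloride → iodide → zinc reagent → Negishi coupling with a (Z)-iodoenoate fixes the 13E side chain.

Key step: step 10

Remark: labdane numbering (C1–C20) is used for all intermediates; the C2 carbinol created in step 10 is carried as an epimer mixture until step 13 removes it, and compounds 1, 5, 9, 10 and 26 are taken as purchasable.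

**Route**

Step 1
Reactants: 1 pent-3-yn-1-ol
Product: 2 5-chloropent-2-yne
Conditions: PPh3, N-chlorosuccinimide, CH2Cl2, 0 °C to rt
Reagents that add atoms: N-chlorosuccinimide, O=C1CCC(=O)N1Cl
Why: Appel-type chlorination (chlorophosphonium activation of the primary alcohol, SN2 by chloride) should give the primary chloride that later becomes the C12 coupling handle; no stereocenter is formed.

Step 2
Reactants: 2 5-chloropent-2-yne
Product: 4 (E)-5-chloro-2-iodopent-2-ene, via alkenylzirconocene chloride 3 (not isolated)
Conditions: Cp2Zr(H)Cl (1.5 equiv), THF, rt to 40 °C; then I2, 0 °C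
Reagents that add atoms: iodine, II
Why: hydrozirconation is a syn addition that, after equilibration with excess hydride, places zirconium on the methyl-bearing alkyne carbon, and iodinolysis with retention should give the E-iodide (methyl cis to the chloroethyl chain).

Step 3
Reactants: 4 (E)-5-chloro-2-iodopent-2-ene; 5 2-[(tert-butyldimethylsilyl)oxy]-N-methoxy-N-methylacetamide
Product: 7 (E)-1-[(tert-butyldimethylsilyl)oxy]-6-chloro-3-methylhex-3-en-2-one, via alkenyllithium 6 (not isolated)
Conditions: t-BuLi (2 equiv), Et2O, −78 °C; then 5, −78 to 0 °C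
Reagents that add atoms: none
Why: iodine–lithium exchange proceeds with retention of alkene geometry and the Weinreb amide acylation stops at the ketone through its chelated tetrahedral intermediate; the primary chloride is inert to t-BuLi at −78 °C.

Step 4
Reactants: 7 (E)-1-[(tert-butyldimethylsilyl)oxy]-6-chloro-3-methylhex-3-en-2-one
Product: 8 (2S,3E)-1-[(tert-butyldimethylsilyl)oxy]-6-chloro-3-methylhex-3-en-2-ol
Conditions: (S)-2-methyl-CBS-oxazaborolidine (10 mol%), BH3·SMe2, THF, −30 °C
Reagents that add atoms: none
Why: Corey–Bakshi–Shibata reduction delivers hydride to one carbonyl face with the alkenyl group as the large and CH2OSi as the small substituent, which should set the 2S carbinol, the only stereocenter set by a catalyst.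

Step 5
Reactants: 9 (2-carboxyethyl)triphenylphosphonium bromide; 10 3-methylbut-2-enal
Product: 12 (3Z)-6-methylhepta-3,5-dienoic acid, via phosphonium ylide carboxylate 11 (not isolated)
Conditions: NaN(SiMe3)2 (2.1 equiv), THF, −78 °C to rt; aq. HCl
Reagents that add atoms: none
Why: Wittig reaction of the non-stabilised ylide under salt-free, low-temperature conditions is kinetically Z-selective, so the future C6=C7 alkene should form as the Z isomer that ring B needs.

Step 6
Reactants: 8 (2S,3E)-1-[(tert-butyldimethylsilyl)oxy]-6-chloro-3-methylhex-3-en-2-ol; 12 (3Z)-6-methylhepta-3,5-dienoic acid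
Product: 13 (2S,3E)-1-[(tert-butyldimethylsilyl)oxy]-6-chloro-3-methylhex-3-en-2-yl (3Z)-6-methylhepta-3,5-dienoate
Conditions: EDC·HCl, DMAP (10 mol%), CH2Cl2, 0 °C
Reagents that add atoms: none
Why: Steglich esterification joins the fragments under nearly neutral conditions without touching the carbinol center and, at 0 °C with little DMAP, without moving the β,γ-alkene into conjugation.

Step 7
Reactants: 13 allylic dienoate ester
Product: 16 methyl (2S,3R,4E)-6-[(tert-butyldimethylsilyl)oxy]-3-(2-chloroethyl)-4-methyl-2-[(1Z)-4-methylpenta-1,3-dien-1-yl]hex-4-enoate, via silyl ketene acetal 14 (not isolated), via carboxylic acid 15 (not isolated)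
Conditions: LiN(i-Pr)2, Me3SiCl, THF, −78 to 40 °C; aq. HCl; then Me3SiCHN2, MeOH–PhMe, 0 °C
Reagents that add atoms: trimethylsilyldiazomethane, C[Si](C)(C)C=[N+]=[N-]
Why: Ireland–Claisen rearrangement: kinetic deprotonation in THF with internal silyl quench should give the E silyl ketene acetal (dienyl group cis to the allylic oxygen), and the chair [3,3] shift with CH2OSi equatorial forms C8–C9, transfers the carbinol chirality to C9, sets C8 from the ketene acetal geometry and creates the E C10=C1 alkene; the acid is methylated under neutral conditions so that C8 is not epimerised.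

Step 8
Reactants: 16 silyl ether methyl ester
Product: 17 methyl (2S,3R,4E)-3-(2-chloroethyl)-6-hydroxy-4-methyl-2-[(1Z)-4-methylpenta-1,3-dien-1-yl]hex-4-enoate
Conditions: HF·pyridine, THF, 0 °C
Reagents that add atoms: none
Why: fluoride cleaves the primary allylic silyl ether (Si–F bond formation) under non-basic conditions that leave the acidic C8–H center and the Z-diene untouched.

Step 9
Reactants: 17 allylic alcohol
Product: 18 methyl (2S,3R,4E)-3-(2-chloroethyl)-4-methyl-2-[(1Z)-4-methylpenta-1,3-dien-1-yl]-6-oxohex-4-enoate
Conditions: MnO2, CH2Cl2, rt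
Reagents that add atoms: none
Why: MnO2 oxidises only the allylic alcohol to the E-enal without base, so C8 and both alkene geometries are kept.

Step 10
Reactants: 18 acyclic enal
Product: 20 decalin alcohol with exocyclic C4 methylene (5R,8S,9R,10S; C2 epimers), via monocyclic aldehyde 19 (not isolated)
Conditions: Me2AlCl (2.5 equiv), CH2Cl2, −78 to 0 °C; aq. NaHCO3
Reagents that add atoms: none
Why: Proposed new method: Me2AlCl binds the enal oxygen, the trisubstituted alkene attacks through C5 at the β-carbon C10 while a hydrogen of a C4 methyl passes to C1 (conjugate ene reaction; ring B closes as a six-membered ring with both reacting π bonds exocyclic), and the aluminium-bound aldehyde 19 so formed is attacked at C2 by the CH2 terminus C3 of the new isopropenyl group with hydrogen transfer from the remaining methyl to oxygen (type 2 carbonyl-ene; ring A closes as a six-membered ring with the alkene carbons C3 and C4 inside the ring), leaving the exocyclic C4 methylene and the C2 alcohol. The closest known reaction type is the alkylaluminium-halide-promoted sequential ene [3+3] annulation of enals or enones with 1,1-di- and trisubstituted alkenes, together with enal-initiated cation–olefin cyclisation; new here is that both ene events run intramolecularly on one chain so that two rings close. C5 and C10 are set in the first ene: ring B forms through a half-chair with the C8 ester and the C9 chloroethyl group equatorial, and the ene array H–C3–C4–C5–C10–C1 is a second chair trans-fused to it, which puts C4 and C1 equatorial and the C10 methyl axial and anti to H5 (trans ring fusion, methyl cis to the C9 chain). The E geometry of the enal turns only H1 toward C9, which favours this conformer, and the second ene then closes ring A in a chair without touching C5 or C10. Site selectivity rests on ring size and cation stability: C5 to C10 gives a six-membered ring and a tertiary cation at C4, whereas attack at the carbonyl carbon or by C4 or C7 would need eight-, seven- or four-membered rings, and the Z C6=C7 alkene is both required for ring B and too poor a nucleophile to compete for the aldehyde. The C2 carbinol is expected as an epimer mixture and is removed in step 13.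

Step 11
Reactants: 20 decalin alcohol with exocyclic C4 methylene
Product: 22 4,4-dimethyl decalin alcohol (5R,8S,9R,10S; C2 epimers), via sulfonyl hydrazide adduct 21 (not isolated)
Conditions: Fe(acac)3 (30 mol%), PhSiH3, CH2=N–NHSO2Me, MeOH–THF, rt; then 60 °C
Reagents that add atoms: formaldehyde N-(methylsulfonyl)hydrazone, C=NNS(C)(=O)=O
Why: Mukaiyama-type hydrogen-atom transfer from an iron hydride to the exocyclic 1,1-disubstituted alkene gives the tertiary C4 radical, which adds to the formaldehyde hydrazone, and thermal loss of sulfinate and N2 from the hydrazide (olefin hydromethylation) leaves the second C4 methyl; the 1,2-disubstituted C6=C7 alkene reacts far more slowly and no stereocenter is created.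

Step 12
Reactants: 22 4,4-dimethyl decalin alcohol
Product: 23 C2 O-(imidazol-1-ylthiocarbonyl) derivative
Conditions: 1,1′-thiocarbonyldiimidazole, DMAP (cat.), ClCH2CH2Cl, 70 °C
Reagents that add atoms: 1,1′-thiocarbonyldiimidazole, S=C(n1ccnc1)n1ccnc1
Why: acyl transfer to the unhindered secondary C2 alcohol gives the thiocarbonyl derivative needed for Barton–McCombie deoxygenation under neutral conditions.

Step 13
Reactants: 23 C2 thiocarbonyl derivative
Product: 24 methyl (1R,2S,4aR,8aS)-1-(2-chloroethyl)-5,5,8a-trimethyl-1,2,4a,5,6,7,8,8a-octahydronaphthalene-2-carboxylate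
Conditions: Bu3SnH, AIBN (cat.), PhMe, 90 °C
Reagents that add atoms: none
Why: Barton–McCombie deoxygenation: the stannyl radical adds to C=S, the C2–O bond fragments and the secondary C2 radical abstracts hydrogen from Bu3SnH, removing the carbinol helper and its stereocenter while the primary chloride reacts much more slowly.

Step 14
Reactants: 24 chloroethyl decalin ester
Product: 25 methyl (1R,2S,4aR,8aS)-1-(2-iodoethyl)-5,5,8a-trimethyl-1,2,4a,5,6,7,8,8a-octahydronaphthalene-2-carboxylate
Conditions: NaI, acetone, reflux
Reagents that add atoms: sodium iodide, [Na+].[I-]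
Why: Finkelstein reaction (SN2, driven by precipitation of NaCl) converts the primary chloride into the iodide needed for zinc insertion.

Step 15
Reactants: 26 methyl 4-hydroxybut-2-ynoate
Product: 27 methyl 4-acetoxybut-2-ynoate
Conditions: Ac2O, pyridine, DMAP (cat.), CH2Cl2, 0 °C
Reagents that add atoms: acetic anhydride, CC(=O)OC(C)=O
Why: acetylation of the primary propargylic alcohol by nucleophilic catalysis installs the acetate of the target.

Step 16
Reactants: 27 methyl 4-acetoxybut-2-ynoate
Product: 28 methyl (Z)-4-acetoxy-3-iodobut-2-enoate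
Conditions: NaI, AcOH, 80 °C
Reagents that add atoms: sodium iodide, [Na+].[I-]
Why: conjugate addition of iodide to the ynoate followed by protonation anti to iodine (hydroiodination in acetic acid) should give the Z-iodoenoate, iodine cis to the ester.

Step 17
Reactants: 25 iodoethyl decalin ester; 28 methyl (Z)-4-acetoxy-3-iodobut-2-enoate
Product: 30 CNP0190145.1, via alkylzinc iodide 29 (not isolated)
Conditions: Zn dust, DMA, 40 °C; then 28, Pd(PPh3)4 (5 mol%), THF, rt
Reagents that add atoms: none
Why: Negishi coupling: zinc inserts into the primary iodide and the alkylzinc couples at zerovalent palladium with the vinyl iodide with retention of geometry, so the C12 chain ends cis to the ester (13E) and the target should be formed.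

**Compound list**

1 | pent-3-yn-1-ol | CC#CCCO | starting material
2 | 5-chloropent-2-yne | CC#CCCCl | intermediate
3 | [(2E)-5-chloropent-2-en-2-yl]zirconocene chloride | C/C(=C\CCCl)[Zr](Cl)(C1C=CC=C1)C1C=CC=C1 | intermediate (not isolated)
4 | (E)-5-chloro-2-iodopent-2-ene | ClCC/C=C(\C)I | intermediate
5 | 2-[(tert-butyldimethylsilyl)oxy]-N-methoxy-N-methylacetamide | CON(C)C(=O)CO[Si](C)(C)C(C)(C)C | starting material
6 | [(2Z)-5-chloropent-2-en-2-yl]lithium | ClCC/C=C(\C)[Li] | intermediate (not isolated)
7 | (E)-1-[(tert-butyldimethylsilyl)oxy]-6-chloro-3-methylhex-3-en-2-one | ClCC/C=C(\C)C(=O)CO[Si](C)(C)C(C)(C)C | intermediate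
8 | (2S,3E)-1-[(tert-butyldimethylsilyl)oxy]-6-chloro-3-methylhex-3-en-2-ol | ClCC/C=C(\C)[C@H](O)CO[Si](C)(C)C(C)(C)C | intermediate
9 | (2-carboxyethyl)triphenylphosphonium bromide | OC(=O)CC[P+](c1ccccc1)(c1ccccc1)c1ccccc1.[Br-] | starting material
10 | 3-methylbut-2-enal | CC(C)=CC=O | starting material
11 | sodium 3-(triphenylphosphoranylidene)propanoate | [Na+].[O-]C(=O)CC=P(c1ccccc1)(c1ccccc1)c1ccccc1 | intermediate (not isolated)
12 | (3Z)-6-methylhepta-3,5-dienoic acid | OC(=O)C/C=C\C=C(C)C | intermediate
13 | (2S,3E)-1-[(tert-butyldimethylsilyl)oxy]-6-chloro-3-methylhex-3-en-2-yl (3Z)-6-methylhepta-3,5-dienoate | ClCC/C=C(\C)[C@H](OC(=O)C/C=C\C=C(C)C)CO[Si](C)(C)C(C)(C)C | intermediate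
14 | E O-trimethylsilyl ketene acetal of 13 (dienyl group cis to the allylic oxygen) | ClCC/C=C(\C)[C@H](O/C(O[Si](C)(C)C)=C\C=C/C=C(C)C)CO[Si](C)(C)C(C)(C)C | intermediate (not isolated)
15 | (2S,3R,4E)-6-[(tert-butyldimethylsilyl)oxy]-3-(2-chloroethyl)-4-methyl-2-[(1Z)-4-methylpenta-1,3-dien-1-yl]hex-4-enoic acid | ClCC[C@@H](/C(C)=C/CO[Si](C)(C)C(C)(C)C)[C@@H](C(=O)O)/C=C\C=C(C)C | intermediate (not isolated)
16 | methyl (2S,3R,4E)-6-[(tert-butyldimethylsilyl)oxy]-3-(2-chloroethyl)-4-methyl-2-[(1Z)-4-methylpenta-1,3-dien-1-yl]hex-4-enoate | ClCC[C@@H](/C(C)=C/CO[Si](C)(C)C(C)(C)C)[C@@H](C(=O)OC)/C=C\C=C(C)C | intermediate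
17 | methyl (2S,3R,4E)-3-(2-chloroethyl)-6-hydroxy-4-methyl-2-[(1Z)-4-methylpenta-1,3-dien-1-yl]hex-4-enoate | ClCC[C@@H](/C(C)=C/CO)[C@@H](C(=O)OC)/C=C\C=C(C)C | intermediate
18 | methyl (2S,3R,4E)-3-(2-chloroethyl)-4-methyl-2-[(1Z)-4-methylpenta-1,3-dien-1-yl]-6-oxohex-4-enoate | ClCC[C@@H](/C(C)=C/C=O)[C@@H](C(=O)OC)/C=C\C=C(C)C | intermediate
19 | methyl (1S,4R,5S,6R)-6-(2-chloroethyl)-5-methyl-5-(2-oxoethyl)-4-(prop-1-en-2-yl)cyclohex-2-ene-1-carboxylate | ClCC[C@@H]1[C@@H](C(=O)OC)C=C[C@H](C(C)=C)[C@@]1(C)CC=O | intermediate (not isolated)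
20 | methyl (1R,2S,4aR,8aS)-1-(2-chloroethyl)-7-hydroxy-8a-methyl-5-methylidene-1,2,4a,5,6,7,8,8a-octahydronaphthalene-2-carboxylate (C7 of the naphthalene = labdane C2, epimer mixture) | ClCC[C@@H]1[C@@H](C(=O)OC)C=C[C@@H]2C(=C)CC(O)C[C@@]12C | intermediate
21 | adduct of 20 carrying CH3 and CH2NHNHSO2Me on labdane C4 (C4 and C2 epimers) | ClCC[C@@H]1[C@@H](C(=O)OC)C=C[C@@H]2C(C)(CNNS(C)(=O)=O)CC(O)C[C@@]12C | intermediate (not isolated)
22 | methyl (1R,2S,4aR,8aS)-1-(2-chloroethyl)-7-hydroxy-5,5,8a-trimethyl-1,2,4a,5,6,7,8,8a-octahydronaphthalene-2-carboxylate (C7 epimers) | ClCC[C@@H]1[C@@H](C(=O)OC)C=C[C@@H]2C(C)(C)CC(O)C[C@@]12C | intermediate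
23 | O-(1H-imidazol-1-ylcarbonothioyl) derivative of 22 | ClCC[C@@H]1[C@@H](C(=O)OC)C=C[C@@H]2C(C)(C)CC(OC(=S)n3ccnc3)C[C@@]12C | intermediate
24 | methyl (1R,2S,4aR,8aS)-1-(2-chloroethyl)-5,5,8a-trimethyl-1,2,4a,5,6,7,8,8a-octahydronaphthalene-2-carboxylate | ClCC[C@@H]1[C@@H](C(=O)OC)C=C[C@@H]2C(C)(C)CCC[C@@]12C | intermediate
25 | methyl (1R,2S,4aR,8aS)-1-(2-iodoethyl)-5,5,8a-trimethyl-1,2,4a,5,6,7,8,8a-octahydronaphthalene-2-carboxylate | ICC[C@@H]1[C@@H](C(=O)OC)C=C[C@@H]2C(C)(C)CCC[C@@]12C | intermediate
26 | methyl 4-hydroxybut-2-ynoate | COC(=O)C#CCO | starting material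
27 | methyl 4-acetoxybut-2-ynoate | COC(=O)C#CCOC(C)=O | intermediate
28 | methyl (Z)-4-acetoxy-3-iodobut-2-enoate | COC(=O)/C=C(\I)COC(C)=O | intermediate
29 | alkylzinc iodide from 25 (C12–ZnI) | I[Zn]CC[C@@H]1[C@@H](C(=O)OC)C=C[C@@H]2C(C)(C)CCC[C@@]12C | intermediate (not isolated)
30 | CNP0190145.1: methyl (1R,2S,4aR,8aS)-1-[(3E)-3-(acetoxymethyl)-5-methoxy-5-oxopent-3-en-1-yl]-5,5,8a-trimethyl-1,2,4a,5,6,7,8,8a-octahydronaphthalene-2-carboxylate (labdane numbering 5R,8S,9R,10S,13E) | COC(=O)/C=C(\CC[C@@H]1[C@@H](C(=O)OC)C=C[C@@H]2C(C)(C)CCC[C@@]12C)COC(C)=O | target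

Total steps: 17. Longest linear sequence: 14 steps (1–4, 6–14, 17).

**Steps most likely to fail**

Step 10. The conjugate ene onto the β,β-disubstituted enal may be slow, so that cationic oligomerisation of the diene takes over. Facial selectivity at C5 and C10 may be poor. In the second ene, chloride capture or alkene migration may compete with hydrogen transfer. The fallback makes the two bonds in separate, precedented operations and sets out from 17. SnCl4 in CH2Cl2 at −78 °C ionises the allylic alcohol, and the allyl cation is captured at C10 by the prenyl alkene (allylic-alcohol-initiated cation–olefin cyclisation), giving the vinyl isopropenyl cyclohexene F1. Hydroboration of the monosubstituted angular vinyl group with 9-BBN and oxidation with NaBO3 gives the primary alcohol F2. Dess–Martin oxidation returns to the route at 19, now isolated, and a separate type 2 carbonyl-ene reaction with Me2AlCl gives 20.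

Step 7. Control of the ketene acetal geometry may be lost with the extended lithium dienolate, which erodes the C8/C9 diastereoselectivity, and the C6=C7 alkene may drift from Z to E at the enolate stage.

Step 11. The hindered tertiary C4 radical may be reduced before it adds to the hydrazone, giving the 4-monomethyl compound, and hydrogen-atom transfer to the ring alkene may compete. The fallback sets out from 18 and delivers the methyl group by a polar path. The first ene reaction alone (Me2AlCl, −78 °C, cold quench) is used to isolate 19. Me3Al in CH2Cl2 (−78 to 0 °C) then effects a Prins-type closure of ring A in which the aluminate passes a methyl group to the tertiary C4 cation (the known cis addition of a carbinol carbon and a methyl group across an alkene with aldehyde–Me3Al). This returns to the route at 22 directly; no compound outside the list is made (F0).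

Further compounds
F1 | step 10 | methyl 6-(2-chloroethyl)-5-ethenyl-5-methyl-4-(prop-1-en-2-yl)cyclohex-2-ene-1-carboxylate, configuration as in 19 | ClCC[C@@H]1[C@@H](C(=O)OC)C=C[C@H](C(C)=C)[C@@]1(C)C=C
F2 | step 10 | methyl 6-(2-chloroethyl)-5-(2-hydroxyethyl)-5-methyl-4-(prop-1-en-2-yl)cyclohex-2-ene-1-carboxylate, configuration as in 19 | ClCC[C@@H]1[C@@H](C(=O)OC)C=C[C@H](C(C)=C)[C@@]1(C)CCO
F0 | step 11 | none | none
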